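The oxane ring is disconnected across O1–C2 and C3–C4. Both carbons are benzylic: C4 carries the 2,6-dioxygenated 4-methoxyphenyl ring A of the chalcone, C2 a 4-oxyphenyl ring. A mild Lewis acid ionises the benzylic alcohol of a (3S)-1-aryl-1,3-diol to the C4 cation, which adds to the (E)-styrene C2=C3 of a skipped diene that already holds C7' and C3'; the resulting C2 cation is captured by the C6 hydroxyl. This one operation joins the two diarylheptanoid halves and sets C2, C3 and C4 from C6 through an all-equatorial chair. C6 and C3' stem from one Brown allylation, C7' from a rhodium-catalysed alkenylation; the chalcone arm is added last.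

Key step: step 14

Remarks on the chemistry
- Numbering used throughout: oxane O1, C2 (4-oxyphenyl), C3, C4 (ring A), C5, C6 (2-arylethyl). Side chain on C3: C7' (aryl), C6'=C5', C4', C3' (OH), C2', C1'. MOM = methoxymethyl, TBS = tert-butyldimethylsilyl.
- Assumption for step 11: (S,S)-Ph-bod is taken to deliver the alkenyl group to the enone face that gives the (3R) ketone; if the sense is the opposite, (R,R)-Ph-bod is used.
- Assumption on supply: 15 and 16 are taken as catalogue compounds; each is otherwise one MOM protection away from the parent phenol.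

Step 1
Reactants: 1 methyl 3-(4-hydroxyphenyl)propanoate
Product: 2 MOM-protected ester
Conditions: MOMCl, i-Pr2NEt, CH2Cl2, 0 °C to rt
Reagents that add atoms: chloromethyl methyl ether (MOMCl), COCCl
Why: Phenol O-alkylation by an activated α-chloro ether under amine base (MOM protection), which leaves the ester untouched.

Step 2
Reactants: 2 MOM-protected ester
Product: 3 MOM-protected 3-arylpropanal
Conditions: i-Bu2AlH (1.05 equiv), CH2Cl2, −78 °C; Rochelle salt work-up
Reagents that add atoms: none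
Why: Partial reduction of a methyl ester; the tetrahedral aluminium hemiacetal is stable at −78 °C and releases the aldehyde only on work-up.

Step 3
Reactants: 3 MOM-protected 3-arylpropanal
Product: 5 (S)-homoallylic alcohol, via homoallyl borinate 4 (not isolated)
Conditions: (+)-Ipc2BOMe, allylmagnesium bromide, Et2O, 0 °C to rt; then 3, −78 °C; NaOH, H2O2
Reagents that add atoms: allylmagnesium bromide, C=CC[Mg]Br (its allyl group is passed on through B-allyldiisopinocampheylborane, C=CCB([C@H]1C[C@H]2C[C@@H]([C@@H]1C)C2(C)C)[C@H]1C[C@H]2C[C@@H]([C@@H]1C)C2(C)C)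
Why: Brown allylboration through a chair Zimmerman–Traxler transition state; the reagent of the (−)-α-pinene series gives the (S) alcohol from an aliphatic aldehyde, and this single centre later becomes both C6 and C3'.

Step 4
Reactants: 5 (S)-homoallylic alcohol
Product: 6 (S)-homoallylic TBS ether
Conditions: TBSCl, imidazole, DMF, rt
Reagents that add atoms: tert-butyldimethylsilyl chloride, CC(C)(C)[Si](C)(C)Cl
Why: Standard silylation of a secondary alcohol; the stereocentre is not involved.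

Step 5
Reactants: 6 (S)-homoallylic TBS ether
Product: 8 (S)-β-silyloxy aldehyde, via vicinal diol 7 (not isolated)
Conditions: OsO4 (2 mol %), NaIO4, 2,6-lutidine, dioxane/H2O, rt
Reagents that add atoms: OsO4, O=[Os](=O)(=O)=O, re-formed by NaIO4, [Na+].[O-][I](=O)(=O)=O (source of the aldehyde oxygen)
Why: Lemieux–Johnson cleavage (dihydroxylation, then periodate glycol cleavage) of the only alkene; it spares the electron-rich aryl MOM ether that ozone could attack.

Step 6
Reactants: 9 5-methoxyresorcinol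
Product: 10 1-methoxy-3,5-bis(methoxymethoxy)benzene
Conditions: MOMCl, i-Pr2NEt, CH2Cl2, 0 °C to rt
Reagents that add atoms: chloromethyl methyl ether (MOMCl), COCCl
Why: Double MOM protection of the two equivalent phenols gives a ring A precursor that is symmetric about the OMe axis.

Step 7
Reactants: 10 1-methoxy-3,5-bis(methoxymethoxy)benzene; 8 (S)-β-silyloxy aldehyde
Product: 12 ring A benzylic alcohol (O6-TBS), via aryllithium 11 (not isolated)
Conditions: n-BuLi, THF, 0 °C; then 8, −78 °C; H2O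
Reagents that add atoms: none
Why: Directed ortho-metalation at the carbon flanked by both MOM ethers (double chelation), then addition to the aldehyde; the new carbinol (C4) should form as an epimer mixture, which is irrelevant because it becomes the cation of step 14.

Step 8
Reactants: 12 ring A benzylic alcohol (O6-TBS)
Product: 13 (3S)-1-aryl-1,3-diol
Conditions: n-Bu4NF, THF, 0 °C to rt
Reagents that add atoms: none
Why: Fluoride desilylation under non-acidic conditions frees the C6 hydroxyl without ionising the very labile benzylic alcohol.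

Step 9
Reactants: 6 (S)-homoallylic TBS ether
Product: 14 (E)-alkenyl pinacol boronate
Conditions: vinylboronic acid pinacol ester (3 equiv), second-generation Grubbs catalyst (5 mol %), CH2Cl2, 40 °C
Reagents that add atoms: vinylboronic acid pinacol ester, C=CB1OC(C)(C)C(C)(C)O1
Why: Olefin cross-metathesis of a terminal alkene with vinyl-B(pin), which is reversible and favours the (E)-alkenyl boronate; this fixes the later C5'=C6' geometry.

Step 10
Reactants: 15 4'-(methoxymethoxy)acetophenone; 16 4-(methoxymethoxy)benzaldehyde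
Product: 17 bis-MOM chalcone
Conditions: KOH, EtOH, rt
Reagents that add atoms: none
Why: Claisen–Schmidt condensation (aldol, then E1cB dehydration) gives the (E)-enone; MOM ethers are stable to base.

Step 11
Reactants: 14 (E)-alkenyl pinacol boronate; 17 bis-MOM chalcone
Product: 18 (3R)-β-alkenyl ketone
Conditions: [Rh(C2H4)2Cl]2 (2.5 mol %), (S,S)-Ph-bod (5.5 mol %), KOH (0.3 equiv), dioxane/H2O, 40 °C
Reagents that add atoms: none
Why: Hayashi–Miyaura conjugate addition: the alkenylrhodium formed by transmetalation adds to the enone β-carbon on the face chosen by the chiral diene, which sets C7' and keeps the E alkene; the remote silyloxy centre has no say.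

Step 12
Reactants: 18 (3R)-β-alkenyl ketone
Product: 19 benzylic alcohol (C1 epimers)
Conditions: NaBH4, MeOH/THF, 0 °C
Reagents that add atoms: none
Why: Borohydride 1,2-reduction of the aryl ketone; the new carbinol centre is removed in the next step, so its configuration is irrelevant.

Step 13
Reactants: 19 benzylic alcohol (C1 epimers)
Product: 20 (E)-styrene skipped diene
Conditions: Burgess reagent, toluene, 50 °C
Reagents that add atoms: none
Why: Burgess dehydration under neutral conditions; only the C3 hydrogens are β to the leaving group, so the conjugated (E)-styrene is the sole regioisomer and the doubly allylic C7'–H is not disturbed.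

Step 14
Reactants: 13 (3S)-1-aryl-1,3-diol; 20 (E)-styrene skipped diene (1.2 equiv)
Product: 23 all-equatorial oxane, via ring A benzylic cation 21 (not isolated), via open-chain C2 cation 22 (not isolated)
Conditions: Ca(NTf2)2 (5 mol %), n-Bu4NPF6 (5 mol %), CH2Cl2, 0 °C to rt
Reagents that add atoms: none
Why: Proposed new method: the Lewis acid ionises only the doubly ortho- and para-oxygenated benzylic alcohol of 13 to cation 21, the 4-alkoxystyrene of 20 (far more nucleophilic than its 1,2-dialkyl alkene) attacks through its β-carbon to form C3–C4 and the 4-alkoxybenzyl cation 22, and the C6 hydroxyl then forms O1–C2 with loss of a proton; this is a formal [4+2] annulation of a 1,4-C,O-dipole with an alkene, whose closest known relatives are the acid-catalysed annulation of ortho-hydroxybenzyl alcohols with styrenes to flavans and Prins-type cation–alkene–oxygen cascades. The oxane closes by 6-exo-trig capture of the quinone-methide-like cation (its C2=C(aryl) π bond lies outside the new ring) in a chair transition state. C6 (R in 21, from step 3) is the only stereocentre of the dipole and sits equatorial in that chair, which puts ring A at C4 equatorial (4,6-cis) and so selects the face of 21; the E alkene geometry becomes the trans relation C2/C3, and the anti relation C3/C4 follows from both substituents being equatorial. C2 is also under thermodynamic control because the 4-alkoxybenzylic C2–O1 bond can re-ionise, and C–C bond formation should be reversible because 21 is more stabilised than 22, so the all-equatorial oxane is the sink; C7' and C3' are carried in unchanged, and the ring, not C7', chooses the alkene face. The step needs selective ionisation of the ring A carbinol without protonation of the styrene, Markovnikov attack, and closure by O1 rather than by a ring A ether oxygen or the C7' aryl ring; the weak calcium catalyst, the aryl-stabilised C2 cation and the free secondary hydroxyl in a six-membered chair are meant to secure these.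

Step 15
Reactants: 23 all-equatorial oxane
Product: 24 ring A bromide
Conditions: NBS (1.0 equiv), CH2Cl2, −78 to 0 °C, dark
Reagents that add atoms: N-bromosuccinimide, O=C1CCC(=O)N1Br
Why: Electrophilic aromatic bromination; the tri-oxygenated ring A is far more reactive than the mono-oxygenated rings or the isolated alkene, and its two free positions are equivalent.

Step 16
Reactants: 16 4-(methoxymethoxy)benzaldehyde
Product: 25 (E)-cinnamoyl Weinreb amide
Conditions: (EtO)2P(O)CH2C(O)N(OMe)Me, NaH, THF, 0 °C to rt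
Reagents that add atoms: diethyl [2-(methoxy(methyl)amino)-2-oxoethyl]phosphonate, CCOP(=O)(OCC)CC(=O)N(C)OC
Why: Horner–Wadsworth–Emmons olefination with a stabilised phosphonate gives the (E)-acrylamide.

Step 17
Reactants: 24 ring A bromide; 25 (E)-cinnamoyl Weinreb amide
Product: 27 fully protected target, via aryllithium 26 (not isolated)
Conditions: t-BuLi (2.1 equiv), THF, −78 °C; then 25, −78 to −20 °C; H2O
Reagents that add atoms: none
Why: Bromine–lithium exchange outruns deprotonation at −78 °C, and the aryllithium (chelated by the flanking OMOM and OMe) adds 1,2 to the Weinreb amide, whose stable chelate releases the chalcone ketone only on work-up.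

Step 18
Reactants: 27 fully protected target
Product: 28 target
Conditions: HCl (conc., catalytic), MeOH/THF, 40 °C
Reagents that add atoms: none
Why: Acid-catalysed acetal exchange removes the seven MOM ethers and the secondary TBS ether in one operation; any reversible ionisation at C2 returns the all-equatorial isomer, which is the target.

Compound list
1 | methyl 3-(4-hydroxyphenyl)propanoate | COC(=O)CCc1ccc(O)cc1 | starting material
2 | methyl 3-[4-(methoxymethoxy)phenyl]propanoate | COCOc1ccc(CCC(=O)OC)cc1 | intermediate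
3 | 3-[4-(methoxymethoxy)phenyl]propanal | COCOc1ccc(CCC=O)cc1 | intermediate
4 | (3S)-1-[4-(methoxymethoxy)phenyl]hex-5-en-3-yl diisopinocampheylborinate (homoallyl borinate) | C=CC[C@@H](OB([C@H]1C[C@H]2C[C@@H]([C@@H]1C)C2(C)C)[C@H]1C[C@H]2C[C@@H]([C@@H]1C)C2(C)C)CCc1ccc(OCOC)cc1 | intermediate
5 | (3S)-1-[4-(methoxymethoxy)phenyl]hex-5-en-3-ol | C=CC[C@@H](O)CCc1ccc(OCOC)cc1 | intermediate
6 | tert-butyl{[(3S)-1-[4-(methoxymethoxy)phenyl]hex-5-en-3-yl]oxy}dimethylsilane | C=CC[C@@H](O[Si](C)(C)C(C)(C)C)CCc1ccc(OCOC)cc1 | intermediate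
7 | (4S)-4-[(tert-butyldimethylsilyl)oxy]-6-[4-(methoxymethoxy)phenyl]hexane-1,2-diol (both C2 epimers) | OCC(O)C[C@@H](O[Si](C)(C)C(C)(C)C)CCc1ccc(OCOC)cc1 | intermediate
8 | (3S)-3-[(tert-butyldimethylsilyl)oxy]-5-[4-(methoxymethoxy)phenyl]pentanal | O=CC[C@@H](O[Si](C)(C)C(C)(C)C)CCc1ccc(OCOC)cc1 | intermediate
9 | 5-methoxyresorcinol (5-methoxybenzene-1,3-diol) | COc1cc(O)cc(O)c1 | starting material
10 | 1-methoxy-3,5-bis(methoxymethoxy)benzene | COCOc1cc(OC)cc(OCOC)c1 | intermediate
11 | [4-methoxy-2,6-bis(methoxymethoxy)phenyl]lithium | [Li]c1c(OCOC)cc(OC)cc1OCOC | intermediate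
12 | (1RS,3S)-3-[(tert-butyldimethylsilyl)oxy]-1-[4-methoxy-2,6-bis(methoxymethoxy)phenyl]-5-[4-(methoxymethoxy)phenyl]pentan-1-ol | COCOc1cc(OC)cc(OCOC)c1C(O)C[C@@H](O[Si](C)(C)C(C)(C)C)CCc1ccc(OCOC)cc1 | intermediate
13 | (1RS,3S)-1-[4-methoxy-2,6-bis(methoxymethoxy)phenyl]-5-[4-(methoxymethoxy)phenyl]pentane-1,3-diol | COCOc1cc(OC)cc(OCOC)c1C(O)C[C@@H](O)CCc1ccc(OCOC)cc1 | intermediate
14 | tert-butyl{[(3S,5E)-1-[4-(methoxymethoxy)phenyl]-6-(4,4,5,5-tetramethyl-1,3,2-dioxaborolan-2-yl)hex-5-en-3-yl]oxy}dimethylsilane | CC1(C)OB(/C=C/C[C@@H](O[Si](C)(C)C(C)(C)C)CCc2ccc(OCOC)cc2)OC1(C)C | intermediate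
15 | 1-[4-(methoxymethoxy)phenyl]ethan-1-one | CC(=O)c1ccc(OCOC)cc1 | starting material
16 | 4-(methoxymethoxy)benzaldehyde | COCOc1ccc(C=O)cc1 | starting material
17 | (E)-1,3-bis[4-(methoxymethoxy)phenyl]prop-2-en-1-one | COCOc1ccc(/C=C/C(=O)c2ccc(OCOC)cc2)cc1 | intermediate
18 | (3R,4E,7S)-7-[(tert-butyldimethylsilyl)oxy]-1,3,9-tris[4-(methoxymethoxy)phenyl]non-4-en-1-one | COCOc1ccc(cc1)C(=O)C[C@H](/C=C/C[C@@H](O[Si](C)(C)C(C)(C)C)CCc1ccc(OCOC)cc1)c1ccc(OCOC)cc1 | intermediate
19 | (1RS,3R,4E,7S)-7-[(tert-butyldimethylsilyl)oxy]-1,3,9-tris[4-(methoxymethoxy)phenyl]non-4-en-1-ol | COCOc1ccc(cc1)C(O)C[C@H](/C=C/C[C@@H](O[Si](C)(C)C(C)(C)C)CCc1ccc(OCOC)cc1)c1ccc(OCOC)cc1 | intermediate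
20 | tert-butyl{[(3S,5E,7S,8E)-1,7,9-tris[4-(methoxymethoxy)phenyl]nona-5,8-dien-3-yl]oxy}dimethylsilane | COCOc1ccc(/C=C/[C@H](/C=C/C[C@@H](O[Si](C)(C)C(C)(C)C)CCc2ccc(OCOC)cc2)c2ccc(OCOC)cc2)cc1 | intermediate
21 | ring A benzylic cation at C4: (3R)-3-hydroxy-1-[4-methoxy-2,6-bis(methoxymethoxy)phenyl]-5-[4-(methoxymethoxy)phenyl]pentan-1-ylium | COCOc1cc(OC)cc(OCOC)c1[CH+]C[C@@H](O)CCc1ccc(OCOC)cc1 | intermediate
22 | open-chain 4-(methoxymethoxy)benzyl cation at C2 after C3–C4 bond formation (C3, C4, C6, C7', C3' as in 23; C6–OH free) | COCOc1ccc(cc1)[CH+][C@H]([C@@H](C[C@@H](O)CCc1ccc(OCOC)cc1)c1c(OCOC)cc(OC)cc1OCOC)[C@H](/C=C/C[C@@H](O[Si](C)(C)C(C)(C)C)CCc1ccc(OCOC)cc1)c1ccc(OCOC)cc1 | intermediate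
23 | tert-butyl{[(3S,5E,7S)-7-[(2S,3R,4R,6S)-4-[4-methoxy-2,6-bis(methoxymethoxy)phenyl]-2-[4-(methoxymethoxy)phenyl]-6-{2-[4-(methoxymethoxy)phenyl]ethyl}oxan-3-yl]-1,7-bis[4-(methoxymethoxy)phenyl]hept-5-en-3-yl]oxy}dimethylsilane | COc1cc(OCOC)c([C@@H]2C[C@H](CCc3ccc(OCOC)cc3)O[C@H](c3ccc(OCOC)cc3)[C@H]2[C@H](/C=C/C[C@@H](O[Si](C)(C)C(C)(C)C)CCc2ccc(OCOC)cc2)c2ccc(OCOC)cc2)c(OCOC)c1 | intermediate
24 | the 3-bromo-4-methoxy-2,6-bis(methoxymethoxy)phenyl analogue of 23 (bromine on ring A between OMe and OMOM) | COc1cc(OCOC)c([C@@H]2C[C@H](CCc3ccc(OCOC)cc3)O[C@H](c3ccc(OCOC)cc3)[C@H]2[C@H](/C=C/C[C@@H](O[Si](C)(C)C(C)(C)C)CCc2ccc(OCOC)cc2)c2ccc(OCOC)cc2)c(OCOC)c1Br | intermediate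
25 | (E)-N-methoxy-3-[4-(methoxymethoxy)phenyl]-N-methylprop-2-enamide | CON(C)C(=O)/C=C/c1ccc(OCOC)cc1 | intermediate
26 | aryllithium from 24 (lithium in place of bromine on ring A) | COc1cc(OCOC)c([C@@H]2C[C@H](CCc3ccc(OCOC)cc3)O[C@H](c3ccc(OCOC)cc3)[C@H]2[C@H](/C=C/C[C@@H](O[Si](C)(C)C(C)(C)C)CCc2ccc(OCOC)cc2)c2ccc(OCOC)cc2)c(OCOC)c1[Li] | intermediate
27 | (E)-1-{3-[(2S,3R,4R,6S)-3-{(1S,2E,5S)-5-[(tert-butyldimethylsilyl)oxy]-1,7-bis[4-(methoxymethoxy)phenyl]hept-2-en-1-yl}-2-[4-(methoxymethoxy)phenyl]-6-{2-[4-(methoxymethoxy)phenyl]ethyl}oxan-4-yl]-6-methoxy-2,4-bis(methoxymethoxy)phenyl}-3-[4-(methoxymethoxy)phenyl]prop-2-en-1-one | COc1cc(OCOC)c([C@@H]2C[C@H](CCc3ccc(OCOC)cc3)O[C@H](c3ccc(OCOC)cc3)[C@H]2[C@H](/C=C/C[C@@H](O[Si](C)(C)C(C)(C)C)CCc2ccc(OCOC)cc2)c2ccc(OCOC)cc2)c(OCOC)c1C(=O)/C=C/c1ccc(OCOC)cc1 | intermediate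
28 | (E)-1-{2,4-dihydroxy-3-[(2S,3R,4R,6S)-3-[(1S,2E,5S)-5-hydroxy-1,7-bis(4-hydroxyphenyl)hept-2-en-1-yl]-2-(4-hydroxyphenyl)-6-[2-(4-hydroxyphenyl)ethyl]oxan-4-yl]-6-methoxyphenyl}-3-(4-hydroxyphenyl)prop-2-en-1-one | COc1cc(O)c([C@@H]2C[C@H](CCc3ccc(O)cc3)O[C@H](c3ccc(O)cc3)[C@H]2[C@H](/C=C/C[C@@H](O)CCc2ccc(O)cc2)c2ccc(O)cc2)c(O)c1C(=O)/C=C/c1ccc(O)cc1 | target

Total step count: 18
Longest linear sequence: 12 steps (1, 2, 3, 4, 9, 11, 12, 13, 14, 15, 17, 18)

Steps most likely to fail

Step 14 (Proposed new method). What may go wrong: cation 22 may lose a proton, or be attacked by the aryl ring on C7' or by a ring A ether oxygen (with loss of MOM), faster than O1 closes. Cation 21 may fragment in a retro-Prins sense, or lose a proton and then ionise at the allylic C6–O bond. The facial relay from C6 to C4 may also be weak. The fallback uses known chemistry, sets out from 18 and 12 and comes back at 23. Ketone 18 is converted (TMSOTf, Et3N, CH2Cl2, 0 °C) into its (Z)-trimethylsilyl enol ether, tert-butyl{[(3S,5E,7S,8Z)-1,7,9-tris[4-(methoxymethoxy)phenyl]-9-[(trimethylsilyl)oxy]nona-5,8-dien-3-yl]oxy}dimethylsilane F1. F1 is alkylated at C3 by the benzylic alcohol 12 under catalytic Bi(OTf)3 (CH2Cl2, −40 °C), a Mukaiyama-type SN1 benzylation of an enol silane, to give the δ-silyloxy ketone (2R,3R,5S)-5-[(tert-butyldimethylsilyl)oxy]-2-{(1S,2E,5S)-5-[(tert-butyldimethylsilyl)oxy]-1,7-bis[4-(methoxymethoxy)phenyl]hept-2-en-1-yl}-3-[4-methoxy-2,6-bis(methoxymethoxy)phenyl]-1,7-bis[4-(methoxymethoxy)phenyl]heptan-1-one F2, whose C3 centre can be equilibrated and whose C4 epimers should be separable. Reductive etherification of F2 (Et3SiH, catalytic BiBr3, MeCN, 0 °C: desilylation, hemiketal, cyclic oxocarbenium ion, axial hydride at C2) then gives 23. The two bonds are made one after the other, no cation is placed on C2 next to the skipped diene, and C2 is set by axial hydride delivery.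

Step 18. What may go wrong: while seven MOM ethers are slowly removed, the acid may close the 2'-hydroxychalcone onto its enone (flavanone formation) and may solvolyse the C2–O1 benzylic ether. The fallback sets out from 24 and comes back at 28. The aryllithium from 24 (t-BuLi, THF, −78 °C) is acylated with N-methoxy-N-methylacetamide to give the methyl ketone analogue of 27 (acetyl in place of the cinnamoyl group on ring A) F3. The same acidic methanolysis is then run on F3, where no enone is present, to give the fully deprotected acetophenone 1-{2,4-dihydroxy-3-[(2S,3R,4R,6S)-3-[(1S,2E,5S)-5-hydroxy-1,7-bis(4-hydroxyphenyl)hept-2-en-1-yl]-2-(4-hydroxyphenyl)-6-[2-(4-hydroxyphenyl)ethyl]oxan-4-yl]-6-methoxyphenyl}ethan-1-one F4. Claisen–Schmidt condensation of F4 with 4-hydroxybenzaldehyde (KOH, EtOH/H2O, rt) builds the chalcone last, under basic conditions in which the chalcone phenolate does not cyclise, and gives 28.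

Step 11. What may go wrong: slow transmetalation of the pinacol boronate with competing protodeboronation, or insufficient facial discrimination on the acyclic diaryl enone. The fallback sets out from 14 and 16 and comes back at 20, so that 18 and 19 are bypassed. Aldehyde 16 and vinylmagnesium bromide (THF, 0 °C) give racemic 1-[4-(methoxymethoxy)phenyl]prop-2-en-1-ol F5. Boronate 14 with KHF2 (MeOH/H2O) gives potassium trifluoro{(1E,4S)-4-[(tert-butyldimethylsilyl)oxy]-6-[4-(methoxymethoxy)phenyl]hex-1-en-1-yl}borate F6. An iridium-catalysed enantioconvergent allylic vinylation of F5 with F6 ([Ir(cod)Cl]2, BINOL-derived phosphoramidite–olefin ligand, acidic promoter, dioxane, rt) gives the branched skipped diene tert-butyl{[(3S,5E,7R)-1,7-bis[4-(methoxymethoxy)phenyl]nona-5,8-dien-3-yl]oxy}dimethylsilane F7. Wittig methylenation of 16 (Ph3PCH3Br, KOt-Bu, THF) gives 4-(methoxymethoxy)styrene F8. Cross-metathesis of the terminal vinyl group of F7 with F8 (second-generation Hoveyda–Grubbs catalyst, CH2Cl2, 40 °C) gives 20.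

Further compounds
F1 | step 14 | tert-butyl{[(3S,5E,7S,8Z)-1,7,9-tris[4-(methoxymethoxy)phenyl]-9-[(trimethylsilyl)oxy]nona-5,8-dien-3-yl]oxy}dimethylsilane | COCOc1ccc(cc1)/C(O[Si](C)(C)C)=C/[C@H](/C=C/C[C@@H](O[Si](C)(C)C(C)(C)C)CCc1ccc(OCOC)cc1)c1ccc(OCOC)cc1
F2 | step 14 | (2R,3R,5S)-5-[(tert-butyldimethylsilyl)oxy]-2-{(1S,2E,5S)-5-[(tert-butyldimethylsilyl)oxy]-1,7-bis[4-(methoxymethoxy)phenyl]hept-2-en-1-yl}-3-[4-methoxy-2,6-bis(methoxymethoxy)phenyl]-1,7-bis[4-(methoxymethoxy)phenyl]heptan-1-one | COCOc1ccc(cc1)C(=O)[C@H]([C@@H](C[C@@H](O[Si](C)(C)C(C)(C)C)CCc1ccc(OCOC)cc1)c1c(OCOC)cc(OC)cc1OCOC)[C@H](/C=C/C[C@@H](O[Si](C)(C)C(C)(C)C)CCc1ccc(OCOC)cc1)c1ccc(OCOC)cc1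
F3 | step 18 | methyl ketone analogue of 27: 1-{3-[(2S,3R,4R,6S)-3-{(1S,2E,5S)-5-[(tert-butyldimethylsilyl)oxy]-1,7-bis[4-(methoxymethoxy)phenyl]hept-2-en-1-yl}-2-[4-(methoxymethoxy)phenyl]-6-{2-[4-(methoxymethoxy)phenyl]ethyl}oxan-4-yl]-6-methoxy-2,4-bis(methoxymethoxy)phenyl}ethan-1-one | COc1cc(OCOC)c([C@@H]2C[C@H](CCc3ccc(OCOC)cc3)O[C@H](c3ccc(OCOC)cc3)[C@H]2[C@H](/C=C/C[C@@H](O[Si](C)(C)C(C)(C)C)CCc2ccc(OCOC)cc2)c2ccc(OCOC)cc2)c(OCOC)c1C(C)=O
F4 | step 18 | 1-{2,4-dihydroxy-3-[(2S,3R,4R,6S)-3-[(1S,2E,5S)-5-hydroxy-1,7-bis(4-hydroxyphenyl)hept-2-en-1-yl]-2-(4-hydroxyphenyl)-6-[2-(4-hydroxyphenyl)ethyl]oxan-4-yl]-6-methoxyphenyl}ethan-1-one | COc1cc(O)c([C@@H]2C[C@H](CCc3ccc(O)cc3)O[C@H](c3ccc(O)cc3)[C@H]2[C@H](/C=C/C[C@@H](O)CCc2ccc(O)cc2)c2ccc(O)cc2)c(O)c1C(C)=O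
F5 | step 11 | racemic 1-[4-(methoxymethoxy)phenyl]prop-2-en-1-ol | C=CC(O)c1ccc(OCOC)cc1
F6 | step 11 | potassium trifluoro{(1E,4S)-4-[(tert-butyldimethylsilyl)oxy]-6-[4-(methoxymethoxy)phenyl]hex-1-en-1-yl}borate | [K+].F[B-](F)(F)/C=C/C[C@@H](O[Si](C)(C)C(C)(C)C)CCc1ccc(OCOC)cc1
F7 | step 11 | tert-butyl{[(3S,5E,7R)-1,7-bis[4-(methoxymethoxy)phenyl]nona-5,8-dien-3-yl]oxy}dimethylsilane | C=C[C@H](/C=C/C[C@@H](O[Si](C)(C)C(C)(C)C)CCc1ccc(OCOC)cc1)c1ccc(OCOC)cc1
F8 | step 11 | 4-(methoxymethoxy)styrene | C=Cc1ccc(OCOC)cc1
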